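## Structural features

The target is a drimane: a trans-fused decalin in which ring A carries only the C4 gem-dimethyl group and ring B carries all the functionality. Five stereocentres lie around ring B (C6–C5–C10–C9–C8, with only the C7 methylene between C6 and C8): 5α-H, the 6β-trienoyloxy group, the 8β- and 9β-carboxyl groups (C12 and C11) and the 10β-methyl on the quaternary ring-fusion carbon. In the chair–chair form O6, the C8 carboxyl and the C10 methyl are all axial on the β face and mutually 1,3-syn, and the 4β-methyl is a further syn-axial neighbour of O6. The 8β-acid is therefore the less stable C8 epimer, O6 is strongly hindered, and O6 and C12 sit at the distance of a bridged γ-lactone. Fragile features are the (2E,4E,6E)-trienoate (nucleophiles, hydrogenation, light), the enolisable centres C8 and C9, and the hydroxy ester/lactone balance between O6 and C12 whenever O6 is free. The real difficulties are the absolute configuration of quaternary C10, the contra-thermodynamic axial carboxyl on C8, and acylation of the axial 6β-oxygen beside it. The key step uses the 1,4-relationship of the C6 oxygen and the C12 carboxyl through C7: with C6 as a ketone this is a γ-keto ester, the product pattern of a one-carbon radical ring expansion of a cyclopentanone β-keto ester in which C6 is still bonded to C8.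

## Logic of the disconnections

21 from 20. The two carboxyl O–allyl bonds are cut. A free diacid beside an acylated O6 cannot be released by hydrolysis without endangering the trienoate, whereas allyl esters leave under neutral palladium catalysis. The last step then touches nothing else; it demands an allyl acceptor that does not add to the triene.

20 from 18 and 19. The C2'=C3' double bond of the side chain is cut. This avoids acylating a very hindered alcohol with a trienoyl electrophile that deconjugates easily, and reduces the acyl group to a two-carbon phosphonoacetate. The forward olefination must be E-selective under a base too weak to epimerise the axial C8 ester.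

18 from 16 and 17. The O6–C1' ester bond is cut. The acyl donor derived from 17 is small and ketene-like, which suits the axial, doubly flanked hydroxyl. Acylation must be faster than closure of O6 onto the C12 ester.

16 from 14. The two allyl C–O bonds are cut and O6–C12 is reconnected. The lactone is the only form in which the 8β configuration is thermodynamically safe; opening it with hydroxide and alkylating both carboxylates frees O6 and protects both acids. The hydroxy diester must be made and used without relactonisation.

14 from 12. The O6–C12 bond is cut. Only the 8β-ester can reach the axial 6β-oxygen, so lactonisation under enolising conditions converts the stable 8α-ester into the required epimer, and equatorial C9 is confirmed on the locked chair. C8 is thus set by ring geometry; the step needs a base that enolises the C8 ester and removal of methanol.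

12 from 11. The C6–H bond is cut. The key step delivers C6 as a ketone, and hydride from the open α face gives the 6β-alcohol. This requires the trans ring fusion, because the facial bias comes from the axial methyls on C4 and C10.

11 from 10. The epimerisable C5–H, C8–H and C9–H bonds are addressed. The radical step cannot alter C5, and a hydrindan-1-one with an angular methyl prefers the cis fusion, so the immediate ring-expansion product is cis-fused and the trans-decalone is a separate, later compound. At the decalone stage the trans-fused isomer with both esters equatorial should be the most stable, so one equilibration sets C5 and C9 (and C8 provisionally) with C10 as the only reference. Nothing but C10 then needs control earlier; the demand is a favourable equilibrium.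

10 from 9. The C6–C7 bond is cut and C6–C8 reconnected (the key step). This turns ring B into a cyclopentanone β-keto ester that carries the whole oxidation pattern (C6 ketone, C8 and C9 esters) and can be reached by electrocyclisation at quaternary C10. The radical must rearrange before it is reduced, and it must choose the ketone over the C12 ester carbonyl, which is also 3-exo to it; that choice is kinetic, not geometric.

9 from 7 and 8. The C7–C8 bond is cut. The β-keto ester carbon is the nucleophile and 8 supplies C7 together with the halogen needed for radical generation. The forward step is a C-alkylation at a hindered tertiary carbon that must use only one C–Br bond of 8.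

7 from 6. The C8–H and C9–H bonds are cut (addition of H2). The enone diester is the direct product of the cyclisation. No stereochemical demand is placed on this step: its facial outcome on a cis-fused bicycle is uncertain and is deliberately not relied upon, since C9 is as base-labile as C8.

6 from 5. The C9–C10 bond is cut. A 4π electrocyclisation forms the bond to the quaternary carbon and is the only enantio-determining step. The bicycle becomes a monocyclic dienone that holds every skeletal carbon except C7. The step needs control of the sense of conrotation and termination by loss of the C9 proton.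

5 from 3 and 4. The C8=C9 double bond is cut (Knoevenagel). Compound 4 brings C9 and C11. The condensation must stop at the alkylidene stage.

3 from 1 and 2. The C6–C8 bond is cut (Roskamp). Compound 1 supplies ring A, C5, C6, C10 and three methyls; 2 supplies C8 and C12.

## Other disconnections considered

Alternative 1: The cut is through C5–C10 and C6–C7, opening both rings to the acyclic triene A1, a 2,3-bis(methoxycarbonyl)butadiene (C7=C8–C9=C10) tethered through C1–C4 to a Z-benzyl enol ether (C5=C6). The forward key step would be an inverse-demand intramolecular Diels–Alder reaction, heated with a chiral Lewis acid held by the vicinal diester, to the trans-fused octalin A2.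
- In its favour: two rings, two C–C bonds and three stereocentres (C5, C6, C10) in one step. O6 arrives with the β configuration as a consequence of the Z geometry. The C8=C9 diester alkene of A2 could in principle give the cis-8β,9β pattern by one α-face hydrogenation. On the configuration of O6, on a kinetically set trans ring fusion and on avoiding any equilibration, this alternative is the better of the two.
- Against it: the diene terminus C10 is disubstituted, so its methyl points inward in the reactive s-cis conformer. The new C5–C10 bond joins a quaternary carbon to a neopentyl one. Z-enol ethers are slow dienophiles and acid-labile under a Lewis acid at elevated temperature. Two-point binding of a vicinal diester for facial control has no close analogy. Hydrogenation of the tetrasubstituted alkene of A2 next to C10 would be hard, and after it the same O6/C12 lactone question returns.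
- Comparison: structurally it is more convergent. Mechanistically it is a concerted cycloaddition in its sterically worst case, set against a radical rearrangement that is well characterised on simpler rings. In step count the key step does more, but A1 needs two stereodefined alkenes and about as many steps as 9, so the totals should be similar, with the risk concentrated in one step.

Alternative 2: The cut is through C8–C12 and C9–C11, so both carboxyl carbons come from carbon monoxide and the precursor is the trans-fused homoallylic alcohol A3. With PdCl2, CuCl2, CO and methanol, O6 would form an alkoxycarbonyl–palladium species that adds syn across C8=C9 on the β face, closing the bridged lactone and placing palladium on C9β; CO insertion and methanolysis would give A4, the same substance as 14.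
- In its favour: two C–C bonds and both C8 and C9 are set kinetically by the tether, with no contra-thermodynamic epimerisation. The C9–palladium intermediate has no syn β-hydrogen (C10 is quaternary, H8 is anti), so carbonylation is its only productive path. C5 and C10 would come from a preformed trans-decalin and are never epimerisable. On control of C5, C8, C9 and C10 this alternative is the better; the endgame from A4 is identical to that of the chosen plan and so equal.
- Against it: the alkene is cyclic, 1,2-disubstituted and neopentyl at C9. The tether is a hindered axial alcohol that must compete with methanol for the acylpalladium. Untethered bis(methoxycarbonylation) from the open α face would give the irreparable 8α,9α-diester. A3 itself needs a longer preparation, including an inversion at C6.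
- Comparison: the key step is more economical (two C–C bonds, one C–O bond and two stereocentres against one bond), and overall length should be similar. A wrong facial course in the carbonylation cannot be repaired, whereas the weak points of the chosen plan (C5, C8, C9) are open to equilibration.

Alternative 3: The cut is through C5–C10 and C8–C9, giving the triene A5 with a 6-silyloxy diene (C5=C6–C7=C8, tert-butyl ester on C8) and a tethered E enoyl oxazolidinone (C9=C10). Under a Cu(SbF6)2–bis(oxazoline) Lewis acid an intramolecular Diels–Alder reaction would give the trans-fused adduct A6.
- In its favour: a chelating enoyl imide with cationic divalent copper is the best established pairing for absolute control among all the key steps compared, and on this point it is better than the electrocyclisation the chosen plan needs. Two rings, two C–C bonds and four stereocentres (C5, C8, C9, C10) form at once. The diene and dienophile are electronically matched (C5 bonds to the β-carbon C10). After hydrolysis of the enol ether, A6 would show the same 6-keto-8,9-dicarboxyl pattern as 11 but with C8 already β and the two carboxyls differentiated.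
- Against it: the dienophile is β,β-disubstituted, which lowers reactivity and disturbs the planar chelate, and it must form quaternary C10 against the neopentyl terminus C5. The diene carries an ester at its far end. A geometrically defined silyl dienol ether is required. Once the ketone is unmasked, C5 and the axial C8 ester are epimerisable. Removing the tert-butyl ester with acid and cleaving the imide late, beside the acyloxy group, adds steps.
- Comparison: it is more convergent and mechanistically well understood, and its length should be similar. Its risk again lies in one sterically extreme cycloaddition, whereas the chosen plan spreads the risk over steps that can each be corrected.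

Key step: step 6

Remark: drimane numbering (β = face of the C10 methyl) is used for all intermediates. In 7, 9 and 10 the centres C8 and C9 are written without configuration because both epimers converge in steps 7 and 9.

Assumption: the sense of induction of the copper–bis(oxazoline) catalyst in step 3 cannot be predicted with certainty; the ligand antipode that gives the (10S) series is the one meant.

Remark: the radical step leaves C5 untouched, so 9 and 10 are drawn with the cis ring fusion expected for the hydrindanone series; the trans-fused ketone is compound 11.

## Route

Step 1
Reactants: 1 β-cyclocitral (2,6,6-trimethylcyclohex-1-ene-1-carbaldehyde); 2 methyl diazoacetate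
Product: 3 methyl 3-oxo-3-(2,6,6-trimethylcyclohex-1-en-1-yl)propanoate
Conditions: SnCl2 (10 mol%), CH2Cl2, rt
Reagents that add atoms: none
Why: Roskamp homologation: the tin-activated aldehyde is attacked by the diazo carbon and a 1,2-hydride shift with loss of N2 gives the β-keto ester directly; the aldehyde is hindered and conjugated but has no enolisable position to divert it.

Step 2
Reactants: 3 methyl 3-oxo-3-(2,6,6-trimethylcyclohex-1-en-1-yl)propanoate; 4 methyl glyoxylate
Product: 5 dimethyl (2Z)-2-[(2,6,6-trimethylcyclohex-1-en-1-yl)carbonyl]but-2-enedioate (Z isomer drawn; E/Z mixture acceptable)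
Conditions: 4 (1.5 equiv), piperidine (cat.), AcOH (cat.), 4 Å molecular sieves, toluene, rt to 50 °C
Reagents that add atoms: none
Why: Knoevenagel condensation of the active methylene with the non-enolisable, highly electrophilic glyoxylate, driven by removal of water; an excess of 4 suppresses Michael addition of a second molecule of 3, and the alkene geometry is irrelevant because the isomers interconvert under the Lewis acid of step 3.

Step 3
Reactants: 5 dimethyl (2Z)-2-[(2,6,6-trimethylcyclohex-1-en-1-yl)carbonyl]but-2-enedioate
Product: 6 dimethyl (3aS,7aR)-3a,7,7-trimethyl-1-oxo-3a,4,5,6,7,7a-hexahydro-1H-indene-2,3-dicarboxylate (cis-fused enone; C10 methyl and H5 both β, C8=C9 double bond)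
Conditions: Cu(SbF6)2 with t-Bu-box, i.e. 2,2'-(propane-2,2-diyl)bis(4-tert-butyl-4,5-dihydro-1,3-oxazole) (20 mol%; enantiomer as required for 6), CH2Cl2, 25–40 °C
Reagents that add atoms: none
Why: Proposed new method: two-point chelation of the β-keto ester by the chiral divalent copper complex gives a pentadienyl cation that closes by conrotatory 4π electrocyclisation to form C9–C10, the bis(oxazoline) choosing the sense of conrotation and thus the C10 configuration, after which the oxyallyl cation loses the acidic C9 proton and ketonises at C5 to the more stable cis-fused enone; the closest known reaction types are copper–bis(oxazoline)-promoted Nazarov cyclisations of 2-alkoxycarbonyl divinyl ketones and acid-promoted Nazarov closures of 2,6,6-trimethylcyclohexenyl ketones to angular-methyl hydrindenones.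

Step 4
Reactants: 6 dimethyl (3aS,7aR)-3a,7,7-trimethyl-1-oxo-3a,4,5,6,7,7a-hexahydro-1H-indene-2,3-dicarboxylate
Product: 7 dimethyl (3aS,7aR)-3a,7,7-trimethyl-1-oxooctahydro-1H-indene-2,3-dicarboxylate (cis-fused β-keto diester; C8 enolisable, C9 as formed)
Conditions: H2 (4 atm), palladium on carbon (Pd/C, 10 wt%), EtOAc, rt
Reagents that add atoms: none
Why: Heterogeneous hydrogenation of the electron-poor tetrasubstituted alkene by cis addition; the configuration left at C9 and at the enolisable C8 is immaterial, because C8 becomes a radical in step 6 and C9 is equilibrated in steps 7 and 9.

Step 5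
Reactants: 7 dimethyl (3aS,7aR)-3a,7,7-trimethyl-1-oxooctahydro-1H-indene-2,3-dicarboxylate; 8 dibromomethane
Product: 9 dimethyl (3aS,7aR)-2-(bromomethyl)-3a,7,7-trimethyl-1-oxooctahydro-1H-indene-2,3-dicarboxylate (bromomethyl on C8; cis-fused)
Conditions: NaH (1.05 equiv), THF–DMPU, 0 °C; then 8 (10 equiv), 45 °C
Reagents that add atoms: none
Why: C-alkylation of the sodium enolate of the β-keto ester with a large excess of dibromomethane, the standard entry to Dowd–Beckwith substrates; one equivalent of base and the excess of electrophile avoid deprotonation at C9 and coupling of two enolates, and the configuration of the new quaternary C8 is irrelevant.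

Step 6
Reactants: 9 dimethyl (3aS,7aR)-2-(bromomethyl)-3a,7,7-trimethyl-1-oxooctahydro-1H-indene-2,3-dicarboxylate
Product: 10 dimethyl (4aR,8aS)-5,5,8a-trimethyl-4-oxodecahydronaphthalene-1,2-dicarboxylate (cis-fused 6-oxodrimane-11,12-dioate, 5β-H, 10β-methyl; C8 and C9 epimers)
Conditions: Bu3SnH (1.3 equiv), AIBN (0.2 equiv), syringe pump over 6 h, PhH (0.01 M), 80 °C
Reagents that add atoms: none
Why: Dowd–Beckwith ring expansion, run as a tin hydride radical chain: Bu3Sn• abstracts bromine from C7, the primary radical adds to the C6 carbonyl in 3-exo-trig fashion, and the cyclopropyloxy radical opens by β-scission of the old C6–C8 bond to the tertiary, ester-stabilised C8 radical, which takes hydrogen from Bu3SnH. The net 1,2-acyl shift forms C6–C7 and inserts C7 into the cyclopentanone, so ring B is closed by ring enlargement (3-exo addition, then fragmentation) and not by a direct six-membered cyclisation. The closest known reaction type is the one-carbon expansion of 2-(halomethyl)-2-alkoxycarbonyl cycloalkanones to 3-oxocycloalkanecarboxylates. No lasting stereocentre is made: C8 is re-formed by hydrogen transfer as an epimer mixture and is settled in steps 7 and 9, whereas C5, C9 and C10 are untouched, so 10 keeps the cis ring fusion of 9. Three selectivities are needed. Rearrangement must outrun direct reduction of the primary radical, which slow addition of the stannane at high dilution secures. The radical must add to the ketone and not to the C12 ester carbonyl, which is equally 3-exo; the far greater rate of radical addition to a ketone carbonyl secures this. The cyclopropyloxy radical must open towards C8 and not back to C7 or towards C5, which the stability of the ester-substituted tertiary radical and the relief of cyclopropane strain secure.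

Step 7
Reactants: 10 dimethyl (4aR,8aS)-5,5,8a-trimethyl-4-oxodecahydronaphthalene-1,2-dicarboxylate
Product: 11 dimethyl (1S,2R,4aS,8aS)-5,5,8a-trimethyl-4-oxodecahydronaphthalene-1,2-dicarboxylate (trans-fused, 5α-H; 8α- and 9β-esters, both equatorial)
Conditions: NaOMe (1 equiv), MeOH, 65 °C
Reagents that add atoms: none
Why: Thermodynamic equilibration through the C5 ketone enolate and the C8 and C9 ester enolates: the trans-fused chair–chair decalone with both esters equatorial is expected to be the most stable diastereomer, because the cis-fused forms must place C6 and C1 axially. C10 cannot epimerise and is the reference centre.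

Step 8
Reactants: 11 dimethyl (1S,2R,4aS,8aS)-5,5,8a-trimethyl-4-oxodecahydronaphthalene-1,2-dicarboxylate
Product: 12 dimethyl (1S,2R,4R,4aS,8aS)-4-hydroxy-5,5,8a-trimethyldecahydronaphthalene-1,2-dicarboxylate (6β-hydroxy, 8α-ester, 9β-ester)
Conditions: NaBH4, MeOH, 0 °C to rt
Reagents that add atoms: none
Why: Hydride attacks the C6 ketone from the α face because the β face is screened by the syn-axial methyl groups on C4 and C10, giving the axial 6β-alcohol as in reductions of 6-oxo steroids and terpenoids; the methyl esters are inert to NaBH4 under these conditions.

Step 9
Reactants: 12 dimethyl (1S,2R,4R,4aS,8aS)-4-hydroxy-5,5,8a-trimethyldecahydronaphthalene-1,2-dicarboxylate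
Product: 14 methyl (5S,6R,8S,9S,10S)-12-oxo-6,12-epoxydriman-11-oate (the 12,6β-lactone with the 9β-methyl ester), via 8β-epimeric hydroxy diester 13 (not isolated)
Conditions: NaOMe (0.5 equiv), toluene–MeOH, 110 °C, MeOH distilled off; AcOH quench
Reagents that add atoms: none
Why: Base epimerisation at C8 through the ester enolate supplies the small equilibrium share of the 8β-ester, whose axial ester and axial 6β-alkoxide are 1,3-syn and close to the bridged γ-lactone as methanol distils, so the lactone fixes C8 as β. C9, still enolisable, settles as the equatorial 9β-ester on the locked chair.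

Step 10
Reactants: 14 methyl (5S,6R,8S,9S,10S)-12-oxo-6,12-epoxydriman-11-oate
Product: 16 diallyl (5S,6R,8S,9S,10S)-6-hydroxydrimane-11,12-dioate, via dipotassium 6β-hydroxydrimane-11,12-dioate 15 (not isolated)
Conditions: KOH, MeOH–H2O, 80 °C; CO2 to pH 8, evaporate; then allyl bromide, DMF, rt
Reagents that add atoms: potassium hydroxide, [K+].[OH-]; allyl bromide, C=CCBr
Why: Saponification opens the lactone by acyl–oxygen cleavage, so C6 and C8 keep their configuration and the C8 carboxylate can no longer enolise, and it also cleaves the hindered C11 methyl ester. After buffering, the dicarboxylate is O-alkylated under conditions too weakly basic to form the 6-alkoxide, which avoids relactonisation.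

Step 11
Reactants: 16 diallyl (5S,6R,8S,9S,10S)-6-hydroxydrimane-11,12-dioate; 17 (diethoxyphosphoryl)acetic acid
Product: 18 diallyl (5S,6R,8S,9S,10S)-6-{[(diethoxyphosphoryl)acetyl]oxy}drimane-11,12-dioate
Conditions: DCC, DMAP (cat.), CH2Cl2, 0 °C to rt
Reagents that add atoms: none
Why: Steglich-type esterification; with DCC the phosphonoacetic acid reacts through a small, ketene-like acyl donor, which is why it esterifies even strongly hindered axial alcohols, and the near-neutral conditions do not promote attack of O6 on the 8β-ester.

Step 12
Reactants: 18 diallyl (5S,6R,8S,9S,10S)-6-{[(diethoxyphosphoryl)acetyl]oxy}drimane-11,12-dioate; 19 (2E,4E)-hexa-2,4-dienal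
Product: 20 diallyl (5S,6R,8S,9S,10S)-6-{[(2E,4E,6E)-octa-2,4,6-trienoyl]oxy}drimane-11,12-dioate
Conditions: LiCl, DBU, MeCN, 0 °C to rt
Reagents that add atoms: none
Why: Horner–Wadsworth–Emmons olefination with LiCl and an amine base: the stabilised phosphonate anion forms the new C2'=C3' bond with E geometry, the 4E,6E geometry comes from 19, and the base is too weak to enolise the C8 and C9 esters.

Step 13
Reactants: 20 diallyl (5S,6R,8S,9S,10S)-6-{[(2E,4E,6E)-octa-2,4,6-trienoyl]oxy}drimane-11,12-dioate
Product: 21 (5S,6R,8S,9S,10S)-6-{[(2E,4E,6E)-octa-2,4,6-trienoyl]oxy}drimane-11,12-dioic acid, i.e. (1S,2S,4R,4aS,8aS)-5,5,8a-trimethyl-4-{[(2E,4E,6E)-octa-2,4,6-trienoyl]oxy}decahydronaphthalene-1,2-dicarboxylic acid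
Conditions: Pd(PPh3)4 (5 mol%), N-methylaniline, THF, rt; dilute aqueous citric acid work-up
Reagents that add atoms: none
Why: Tsuji–Trost deallylation: zerovalent palladium ionises the allyl esters and the weakly nucleophilic amine takes up the allyl groups, a neutral, non-hydrolytic and non-reductive deprotection that leaves the trienoate ester, the triene and all stereocentres untouched.

## Compound list

1 | β-cyclocitral (2,6,6-trimethylcyclohex-1-ene-1-carbaldehyde) | CC1=C(C=O)C(C)(C)CCC1 | starting material
2 | methyl diazoacetate | COC(=O)C=[N+]=[N-] | starting material
3 | methyl 3-oxo-3-(2,6,6-trimethylcyclohex-1-en-1-yl)propanoate | COC(=O)CC(=O)C1=C(C)CCCC1(C)C | intermediate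
4 | methyl glyoxylate | COC(=O)C=O | starting material
5 | dimethyl (2Z)-2-[(2,6,6-trimethylcyclohex-1-en-1-yl)carbonyl]but-2-enedioate | COC(=O)/C=C(\C(=O)OC)C(=O)C1=C(C)CCCC1(C)C | intermediate
6 | dimethyl (3aS,7aR)-3a,7,7-trimethyl-1-oxo-3a,4,5,6,7,7a-hexahydro-1H-indene-2,3-dicarboxylate | O=C1C(C(=O)OC)=C(C(=O)OC)[C@@]2(C)CCCC(C)(C)[C@@H]12 | intermediate
7 | dimethyl (3aS,7aR)-3a,7,7-trimethyl-1-oxooctahydro-1H-indene-2,3-dicarboxylate (C8/C9 epimers) | O=C1C(C(=O)OC)C(C(=O)OC)[C@@]2(C)CCCC(C)(C)[C@@H]12 | intermediate
8 | dibromomethane | BrCBr | starting material
9 | dimethyl (3aS,7aR)-2-(bromomethyl)-3a,7,7-trimethyl-1-oxooctahydro-1H-indene-2,3-dicarboxylate | O=C1C(CBr)(C(=O)OC)C(C(=O)OC)[C@@]2(C)CCCC(C)(C)[C@@H]12 | intermediate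
10 | dimethyl (4aR,8aS)-5,5,8a-trimethyl-4-oxodecahydronaphthalene-1,2-dicarboxylate (cis-fused; C8/C9 epimers) | O=C1CC(C(=O)OC)C(C(=O)OC)[C@@]2(C)CCCC(C)(C)[C@@H]12 | intermediate
11 | dimethyl (1S,2R,4aS,8aS)-5,5,8a-trimethyl-4-oxodecahydronaphthalene-1,2-dicarboxylate | O=C1C[C@@H](C(=O)OC)[C@H](C(=O)OC)[C@@]2(C)CCCC(C)(C)[C@H]12 | intermediate
12 | dimethyl (1S,2R,4R,4aS,8aS)-4-hydroxy-5,5,8a-trimethyldecahydronaphthalene-1,2-dicarboxylate | O[C@@H]1C[C@@H](C(=O)OC)[C@H](C(=O)OC)[C@@]2(C)CCCC(C)(C)[C@H]12 | intermediate
13 | dimethyl (1S,2S,4R,4aS,8aS)-4-hydroxy-5,5,8a-trimethyldecahydronaphthalene-1,2-dicarboxylate (8β-epimer of 12) | O[C@@H]1C[C@H](C(=O)OC)[C@H](C(=O)OC)[C@@]2(C)CCCC(C)(C)[C@H]12 | intermediate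
14 | methyl (5S,6R,8S,9S,10S)-12-oxo-6,12-epoxydriman-11-oate | O=C3O[C@@H]1C[C@H]3[C@H](C(=O)OC)[C@@]2(C)CCCC(C)(C)[C@H]12 | intermediate
15 | dipotassium (5S,6R,8S,9S,10S)-6-hydroxydrimane-11,12-dioate | O[C@@H]1C[C@H](C(=O)[O-])[C@H](C(=O)[O-])[C@@]2(C)CCCC(C)(C)[C@H]12.[K+].[K+] | intermediate
16 | diallyl (5S,6R,8S,9S,10S)-6-hydroxydrimane-11,12-dioate | O[C@@H]1C[C@H](C(=O)OCC=C)[C@H](C(=O)OCC=C)[C@@]2(C)CCCC(C)(C)[C@H]12 | intermediate
17 | (diethoxyphosphoryl)acetic acid | CCOP(=O)(CC(=O)O)OCC | starting material
18 | diallyl (5S,6R,8S,9S,10S)-6-{[(diethoxyphosphoryl)acetyl]oxy}drimane-11,12-dioate | CCOP(=O)(OCC)CC(=O)O[C@@H]1C[C@H](C(=O)OCC=C)[C@H](C(=O)OCC=C)[C@@]2(C)CCCC(C)(C)[C@H]12 | intermediate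
19 | (2E,4E)-hexa-2,4-dienal | C/C=C/C=C/C=O | starting material
20 | diallyl (5S,6R,8S,9S,10S)-6-{[(2E,4E,6E)-octa-2,4,6-trienoyl]oxy}drimane-11,12-dioate | C/C=C/C=C/C=C/C(=O)O[C@@H]1C[C@H](C(=O)OCC=C)[C@H](C(=O)OCC=C)[C@@]2(C)CCCC(C)(C)[C@H]12 | intermediate
21 | (5S,6R,8S,9S,10S)-6-{[(2E,4E,6E)-octa-2,4,6-trienoyl]oxy}drimane-11,12-dioic acid | C/C=C/C=C/C=C/C(=O)O[C@@H]1C[C@H](C(=O)O)[C@H](C(=O)O)[C@@]2(C)CCCC(C)(C)[C@H]12 | target

## Step count and least certain steps

Total step count: 13. Longest linear sequence: 13 steps (1 to 21); compounds 2, 4, 8, 17 and 19 are commercial and enter directly.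

Step 3 (bears the label). The closure may be slow because the ring methyl is forced to the inside of the pentadienyl cation. The sense of conrotation at the quaternary terminus may be poorly controlled. A Wagner–Meerwein shift to the oxyallyl cation, which has no β-hydrogen on the ring side, may compete with loss of the C9 proton. The chelating product may inhibit the catalyst. The fallback uses known chemistry and replaces asymmetric catalysis by resolution. It sets out from 5, which is cyclised with an achiral promoter of the kind established for 2-alkoxycarbonyl dienones and for trimethylcyclohexenyl ketones (Cu(OTf)2, 10 mol%, ClCH2CH2Cl, 60 °C, or MeSO3H) to the racemic cis-fused enone F1. This is resolved by preparative chromatography on a chiral stationary phase, and the route is rejoined at 6.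

Step 6 (key step). The primary radical may be reduced before it rearranges, or may be diverted by 1,5-hydrogen transfer from the C10 methyl or C1; both processes return an unexpanded hydrindanone. The fallback abandons the radical and performs the same C7 insertion with an organozinc reagent. It sets out from 7, which is treated with Et2Zn and CH2I2 in CH2Cl2 at 0 °C to rt (zinc-carbenoid chain extension of β-keto esters). The zinc enolate is cyclopropanated, and the zinc cyclopropanolate fragments at the old C6–C8 bond and is protonated on work-up. The route is rejoined at 10 and no new compound is made (F0).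

Step 7. The ring-fusion equilibrium may not lie far enough on the trans side, because the gem-dimethyl group next to C5 strains both fusions, so that cis-fused ketone persists. The fallback replaces thermodynamic by kinetic control at C5. It sets out from 10, which is brominated at the ring-fusion α-carbon through the more substituted enol (Br2, AcOH, cat. HBr, rt) to the 5-bromo ketone F2. Reduction with Bu3SnH and AIBN in PhH at 80 °C passes through the planar C5 radical, which should take hydrogen on the α face, away from the axial methyls on C4 and C10, and give the trans-fused ketone F3 as a mixture of C8 and C9 epimers. Reduction as in step 8 gives the 6β-alcohols F4, which are submitted to the conditions of step 9, where C8 and C9 converge; the route is rejoined at 14.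

Step 11. Acylation of the axial, doubly flanked 6β-hydroxyl may be slow, and loss of the hydroxy ester by closure of O6 onto the C12 allyl ester may compete. The fallback installs a smaller and more reactive two-carbon acyl group first and builds the phosphonate afterwards. It sets out from 16, which is acylated with bromoacetyl bromide and pyridine in CH2Cl2 at −20 °C to the bromoacetate F5. A Michaelis–Arbuzov reaction with P(OEt)3 at 110 °C then gives the phosphonate, and the route is rejoined at 18.

Step 5. The hindered enolate may react on oxygen. The second C–Br bond may link two enolates. Deprotonation at C9 may lead to closure of a cyclopropane onto the bromomethyl group. The fallback introduces C7 at the alcohol oxidation level. It sets out from 7, which undergoes aldol hydroxymethylation (aqueous CH2O, KHCO3, THF, rt) to the hydroxymethyl keto diester F6. An Appel reaction (CBr4, PPh3, CH2Cl2) converts this to the bromide, and the route is rejoined at 9.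

## Further compounds

F1 | step 3 | racemic dimethyl 3a,7,7-trimethyl-1-oxo-3a,4,5,6,7,7a-hexahydro-1H-indene-2,3-dicarboxylate (6 together with its enantiomer) | O=C1C(C(=O)OC)=C(C(=O)OC)C2(C)CCCC(C)(C)C12
F0 | step 6 | none | none
F2 | step 7 | dimethyl 5-bromo-6-oxodrimane-11,12-dioate (10β-methyl; C5, C8, C9 as mixtures) | O=C1CC(C(=O)OC)C(C(=O)OC)[C@@]2(C)CCCC(C)(C)C12Br
F3 | step 7 | dimethyl 6-oxo-5α-drimane-11,12-dioate (trans-fused; C8/C9 epimers) | O=C1CC(C(=O)OC)C(C(=O)OC)[C@@]2(C)CCCC(C)(C)[C@H]12
F4 | step 7 | dimethyl 6β-hydroxy-5α-drimane-11,12-dioate (C8/C9 epimers) | O[C@@H]1CC(C(=O)OC)C(C(=O)OC)[C@@]2(C)CCCC(C)(C)[C@H]12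
F5 | step 11 | diallyl (5S,6R,8S,9S,10S)-6-(bromoacetoxy)drimane-11,12-dioate | BrCC(=O)O[C@@H]1C[C@H](C(=O)OCC=C)[C@H](C(=O)OCC=C)[C@@]2(C)CCCC(C)(C)[C@H]12
F6 | step 5 | dimethyl (3aS,7aR)-2-(hydroxymethyl)-3a,7,7-trimethyl-1-oxooctahydro-1H-indene-2,3-dicarboxylate | O=C1C(CO)(C(=O)OC)C(C(=O)OC)[C@@]2(C)CCCC(C)(C)[C@@H]12
A1 | alternative 1 | dimethyl (2Z)-2-[(7Z)-8-(benzyloxy)-6,6-dimethyloct-7-en-2-ylidene]-3-methylidenebutanedioate | C=C(C(=O)OC)/C(C(=O)OC)=C(\C)CCCC(C)(C)/C=C\OCc1ccccc1
A2 | alternative 1 | dimethyl 6β-(benzyloxy)drim-8-ene-11,12-dioate (trans-fused, 5α-H, 10β-methyl) | c1ccccc1CO[C@@H]1CC(C(=O)OC)=C(C(=O)OC)[C@@]2(C)CCCC(C)(C)[C@H]12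
A3 | alternative 2 | 11,12-dinordrim-8-en-6β-ol (trans-fused, 5α-H, 10β-methyl) | O[C@@H]1CC=C[C@@]2(C)CCCC(C)(C)[C@H]12
A4 | alternative 2 | methyl 12-oxo-6β,12-epoxydriman-11-oate (8β,9β; identical with 14) | O=C3O[C@@H]1C[C@H]3[C@H](C(=O)OC)[C@@]2(C)CCCC(C)(C)[C@H]12
A5 | alternative 3 | tert-butyl (2E,4Z,10E)-4-[(tert-butyldimethylsilyl)oxy]-6,6,10-trimethyl-12-oxo-12-(2-oxo-1,3-oxazolidin-3-yl)dodeca-2,4,10-trienoate | O=C1OCCN1C(=O)/C=C(\C)CCCC(C)(C)/C=C(O[Si](C)(C)C(C)(C)C)/C=C/C(=O)OC(C)(C)C
A6 | alternative 3 | tert-butyl 6-[(tert-butyldimethylsilyl)oxy]-11-oxo-11-(2-oxo-1,3-oxazolidin-3-yl)drim-6-en-12-oate (5α-H, 8β, 9β, 10β-methyl) | CC(C)(C)[Si](C)(C)OC1=C[C@H](C(=O)OC(C)(C)C)[C@H](C(=O)N3CCOC3=O)[C@@]2(C)CCCC(C)(C)[C@H]12
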